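## The problem

Compound 20 is a flavan-3-ol dimer. An upper 5-deoxy unit (aromatic ring A, pendant ring B, pyran ring C) is bonded through C4 to C8 of the phloroglucinol-type ring D of a lower (2R,3R)-epiafzelechin unit (pendant ring E, pyran ring F). The junction has to be made at C8 of ring D and not at the equally electron-rich C6, and it is the most acid-labile bond of the molecule. The upper unit carries three contiguous stereocentres, C2 (R), C3 (S) and C4 (S), with ring B, the hydroxyl and ring D all trans; the lower unit brings the cis pair C2 (R), C3 (R) of 1. The lower centres lie too far from the upper ones to control them, so the upper triad needs its own relay: C2 can set C3, and the C3 oxygen can set C4. C4 is the hard centre, because a nucleophile adding to a flavan C4 cation normally enters anti to the C3 oxygen, which is the right face for an incoming ring D but the wrong face for an incoming hydrogen. Six phenols make the free compound sensitive to air and base, and both benzylic C2–O bonds ionise in acid, so every oxygen is carried as a benzyl ether to the last step. The feature that opens the molecule is that C3 (a carbinol carbon) and C4 (a diarylmethine carbon bonded to C4a of ring A and C8 of ring D) are neighbours and can both be written as carbonyl carbons: a ring A–ring D diaryl ketone and an aldehyde on the carbon that carries ring B and O1. A reductive C3–C4 coupling then closes ring C.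

## Retrosynthesis

**20 from 19.** The six O–benzyl bonds are cut first. Benzyl is the only protecting group class in 19, so one hydrogenolysis should finish the synthesis. The forward step must leave the benzylic C2–O1 bonds and the doubly benzylic C4–H intact.

**19 from 17 and 16.** The C4–H bond is cut and replaced by a C4–OH, which leads to the 3,4-diol 16. The neighbouring cut, C4–C8 of ring D with ring D as nucleophile, would set C4 in the natural sense but brings the C6/C8 choice and over-arylation. Cutting C4–H instead turns C4 into a former carbonyl carbon, which is what the ring closure below requires. The price is that the forward reaction must deliver hydride cis to O3, against the usual bias. For that reason the hydride is tied to O3 as a hydridosilyl ether (17) and is the only hydride present when C4 is ionised.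

**16 from 15.** The C3–C4 bond is cut, which opens ring C to keto aldehyde 15. This single cut removes one ring and two stereocentres and leaves an open-chain aryl ether with one stereocentre (C2). Against cutting O1–C2 or O1–C8a, it has the advantage that C4 already carries both aryl groups as a ketone, so the interflavan bond is made by simple carbonyl chemistry. The forward reaction is a ketyl–aldehyde pinacol cyclisation with SmI2, used as a titrated solution at −78 °C in place of an electrode so that the labile aldehyde has the shortest possible lifetime. It has to place O3 trans to ring B; the configuration at C4 is not asked for, since it is erased on the way to 19.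

**15 from 14, and 14 from 4 and 11.** The two carbonyl groups of 15 are taken back to the alcohols of 14, and the bond between the carbinol carbon and C8 of ring D is then cut. This gives two fragments of similar size: the 8-bromo lower unit 4, a source of aryllithium 12, and aldehyde 11. Bromination fixes C8 against C6 before the coupling. The carbinol configuration in 13 and 14 does not matter. The forward addition has to tolerate a hindered, di-ortho-substituted aryllithium, which is why C2 is carried next to a silyl-protected alcohol and not next to a carbonyl group at this stage.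

**11 from 10, 9 and 8, and 8 from 6 and 7.** The O1–C2 bond is cut between the ring A phenol 7 and the mandelate 6. The forward Mitsunobu etherification inverts the (S) alcohol to the (R) ether. It is placed first, on a small and unhindered phenol, and the ester is reduced in the next step (9), so that C2 is adjacent to a carbonyl group for one step only. Selective benzylic oxidation (10) and silylation (11) then distinguish the two primary alcohols.

**4 from 3, 2 and 1; 6 from 5.** The lower unit is purchased epiafzelechin 1, benzylated in two stages (2, 3) and brominated at C8 (4). Mandelate 6 comes from acid 5 by one double benzylation. All lower stereocentres and C2 of the upper unit therefore come from the two chiral starting materials.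

## Roads not taken

**Alternative 1:** Ring F of the lower unit is closed last by cutting lower C4–C4a. In the forward step a Lewis acid activates the terminal epoxide of epoxy ether A2, and the one free carbon ortho to the ring D ether oxygen attacks the CH2 terminus to give A1 with the lower 3-OH revealed. The merits are real. The 4→8 regiochemistry is fixed by construction, no bromination is needed, and there is neither a labile α-aryloxy aldehyde nor a reductive step. The weak points are specific to this target. Attack at the primary epoxide carbon (6-endo) competes with attack at the secondary carbon (5-exo), which Lewis acid activation tends to favour and which would give a dihydrobenzofuran. The Lewis acid also acts on a molecule that already contains the acid-labile C4–C8 bond and two p-alkoxybenzylic ethers. Building A2 means etherifying a hindered phenol at a secondary p-alkoxybenzylic carbon and making both lower stereocentres from scratch, whereas the chosen plan buys them in 1. Alternative 1 is gentler in redox terms; the chosen plan sets against that a purchased lower unit and a ring closure without an inherent regiochemical bias in the wrong direction.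

**Alternative 2:** Three bonds are cut at once: C4–C8 of ring D, C3–C4 and O1–C2. In the forward step aryl Grignard A4 adds to O-Boc aldehyde A5, Boc migration and loss of the carbonate unmask o-quinone methide A6, and E-styrylboronate A7 adds in an endo [4+2] reaction to give boronate A3, whose C–B bond is then oxidised with retention. This road is clearly better in step count and convergence, needs no late cation, and takes the 2,3-trans relation directly from the E-alkene. Its weakness is absolute control. The only chiral information is in the lower unit, whose centres are far from the two faces of A6, so both enantiomeric series of the upper unit should form and A3 would be a mixture of diastereomers. The endo preference and the geometry of A6 are also less certain with a di-ortho-substituted aryl group on the methide carbon, and a vinylboronate is a weak partner for a donor-stabilised quinone methide. The chosen plan is much longer; what it sets against this is a traceable source for every upper stereocentre: C2 from 5, C3 from C2, C4 from O3.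

**Alternative 3:** The O1–C8a bond is cut. In the forward step a zerovalent palladium catalyst with a bulky biaryl phosphine, or a monovalent copper catalyst, couples the C2 hydroxyl of bromo alcohol A9 with the ring A aryl bromide and gives hepta-O-benzyl compound A8 with retention at every centre. The end of this road is safer than the end of the chosen one. It has no ionisation at C4 and no acid, and A8 needs only hydrogenolysis. The difficulty is moved to A9, an open-chain stereotriad whose diarylmethine carbon carries the bulky lower unit and an ortho-bromoaryl group, with no ring to direct its construction. In the coupling, the metal alkoxide of a hindered secondary benzylic alcohol can also undergo β-hydride elimination. The chosen plan accepts a riskier C4 step in return for making the C4–C8 bond by a plain aryllithium addition and closing the ring and setting C3 in one operation.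

Key step: step 11

Assumption: 1, 5 and 7 are taken as purchased single compounds (1 as the isolated natural product, 5 as the resolved acid), and the C4 configuration of 16 is treated as immaterial because step 13 passes through the planar C4 cation.

## Route

Step 1
Reactants: 1 (−)-epiafzelechin
Product: 2 5,7,4'-tri-O-benzyl-(−)-epiafzelechin
Conditions: BnBr (3.3 equiv), K2CO3, DMF, 0 °C → rt
Reagents that add atoms: benzyl bromide, BrCc1ccccc1
Why: Williamson etherification; carbonate deprotonates only the three phenols, the secondary 3-OH stays free and the C2/C3 centres are not involved.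

Step 2
Reactants: 2 5,7,4'-tri-O-benzyl-(−)-epiafzelechin
Product: 3 3,5,7,4'-tetra-O-benzyl-(−)-epiafzelechin
Conditions: NaH, BnBr, DMF, 0 °C → rt
Reagents that add atoms: benzyl bromide, BrCc1ccccc1
Why: Williamson benzylation of the remaining alkoxide removes the last acidic proton before the organolithium step and leaves one protecting group class for the end.

Step 3
Reactants: 3 3,5,7,4'-tetra-O-benzyl-(−)-epiafzelechin
Product: 4 8-bromo-3,5,7,4'-tetra-O-benzyl-(−)-epiafzelechin
Conditions: NBS (1.0 equiv), CH2Cl2, −78 → 0 °C
Reagents that add atoms: N-bromosuccinimide, O=C1CCC(=O)N1Br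
Why: Electrophilic aromatic bromination; 5,7-di-O-benzyl flavans are brominated at C8 in preference to C6, and ring E with one ether oxygen is far less activated than ring D.

Step 4
Reactants: 5 (S)-4-hydroxymandelic acid
Product: 6 benzyl (S)-2-[4-(benzyloxy)phenyl]-2-hydroxyacetate
Conditions: BnBr (2.2 equiv), K2CO3, DMF, rt
Reagents that add atoms: benzyl bromide, BrCc1ccccc1
Why: O-alkylation of carboxylate and phenoxide; the secondary alcohol is not deprotonated by carbonate and the stereocentre takes no part.

Step 5
Reactants: 6 benzyl (S)-2-[4-(benzyloxy)phenyl]-2-hydroxyacetate; 7 4-(benzyloxy)-2-hydroxybenzaldehyde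
Product: 8 benzyl (R)-2-[5-(benzyloxy)-2-formylphenoxy]-2-[4-(benzyloxy)phenyl]acetate
Conditions: PPh3, DIAD, THF, 0 °C → rt
Reagents that add atoms: none
Why: Mitsunobu etherification; the acidic salicylaldehyde-type phenol displaces the oxyphosphonium of the α-hydroxy ester by SN2 with inversion, (S) to (R), and the ester group next to the carbon disfavours ionisation.

Step 6
Reactants: 8 benzyl (R)-2-[5-(benzyloxy)-2-formylphenoxy]-2-[4-(benzyloxy)phenyl]acetate
Product: 9 (R)-2-[5-(benzyloxy)-2-(hydroxymethyl)phenoxy]-2-[4-(benzyloxy)phenyl]ethan-1-ol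
Conditions: DIBAL-H (5 equiv), CH2Cl2, −78 → 0 °C; aq potassium sodium tartrate
Reagents that add atoms: none
Why: Non-basic hydride reduction of aldehyde and ester to the two primary alcohols; it removes the carbonyl group next to C2 at once, so this centre can no longer enolise.

Step 7
Reactants: 9 (R)-2-[5-(benzyloxy)-2-(hydroxymethyl)phenoxy]-2-[4-(benzyloxy)phenyl]ethan-1-ol
Product: 10 4-(benzyloxy)-2-{(R)-1-[4-(benzyloxy)phenyl]-2-hydroxyethoxy}benzaldehyde
Conditions: activated MnO2, CH2Cl2, rt
Reagents that add atoms: none
Why: MnO2 oxidises benzylic alcohols selectively; the aliphatic primary alcohol is not activated and should remain.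

Step 8
Reactants: 10 4-(benzyloxy)-2-{(R)-1-[4-(benzyloxy)phenyl]-2-hydroxyethoxy}benzaldehyde
Product: 11 4-(benzyloxy)-2-{(R)-1-[4-(benzyloxy)phenyl]-2-[(tert-butyldimethylsilyl)oxy]ethoxy}benzaldehyde
Conditions: TBSCl, imidazole, DMF, 0 °C → rt
Reagents that add atoms: tert-butyldimethylsilyl chloride, CC(C)(C)[Si](C)(C)Cl
Why: Standard silylation of a primary alcohol; it masks the only acidic proton of the electrophile.

Step 9
Reactants: 4 8-bromo-3,5,7,4'-tetra-O-benzyl-(−)-epiafzelechin; 11 4-(benzyloxy)-2-{(R)-1-[4-(benzyloxy)phenyl]-2-[(tert-butyldimethylsilyl)oxy]ethoxy}benzaldehyde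
Product: 14 carbinol alcohol (R)-2-[5-(benzyloxy)-2-{hydroxy[(2R,3R)-3,5,7-tris(benzyloxy)-2-[4-(benzyloxy)phenyl]chroman-8-yl]methyl}phenoxy]-2-[4-(benzyloxy)phenyl]ethan-1-ol (both epimers at the new carbinol carbon), via 8-lithio arene 12 (not isolated), via silyl-protected carbinol 13 (not isolated)
Conditions: 4, n-BuLi, THF, −78 °C; then 11, −78 → −20 °C; then TBAF, THF, rt
Reagents that add atoms: none
Why: Bromine–lithium exchange, 1,2-addition of the aryllithium to the aldehyde and fluoride desilylation; 8-lithiated perbenzylated flavan-3-ols are known to add to carbonyl groups, and the uncontrolled carbinol centre is removed by the oxidation in step 10.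

Step 10
Reactants: 14 carbinol alcohol
Product: 15 (R)-2-[5-(benzyloxy)-2-{(2R,3R)-3,5,7-tris(benzyloxy)-2-[4-(benzyloxy)phenyl]chromane-8-carbonyl}phenoxy]-2-[4-(benzyloxy)phenyl]acetaldehyde
Conditions: Dess–Martin periodinane (3 equiv), NaHCO3, CH2Cl2, 0 °C → rt; filtered cold and used at once
Reagents that add atoms: none
Why: Dess–Martin oxidation of both alcohols under buffered, base-free conditions, the mildest access to an epimerisable α-aryloxy aldehyde; the diarylcarbinol becomes the ketone in the same operation.

Step 11
Reactants: 15 keto aldehyde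
Product: 16 (2R,3R,4R)-7-(benzyloxy)-2-[4-(benzyloxy)phenyl]-4-{(2R,3R)-3,5,7-tris(benzyloxy)-2-[4-(benzyloxy)phenyl]chroman-8-yl}chromane-3,4-diol (3,4-cis-diol, 2,3-trans)
Conditions: SmI2 (2.5 equiv), THF, −78 → −30 °C, 15 added slowly (final 5 mM); then aq NaHCO3
Reagents that add atoms: none
Why: SmI2 (divalent samarium) gives one electron to the diaryl ketone, whose ketyl is spread over rings A and D; the ketyl carbon C4, held with the aldehyde oxygen on the same trivalent samarium centre, adds to the aldehyde carbon C3, and a second SmI2 reduces the resulting oxygen radical to the samarium diolate that work-up protonates. The closest known reaction type is the SmI2-mediated intramolecular pinacol cross-coupling of keto aldehydes and dialdehydes to cyclic cis-1,2-diols. Ring C closes in the 6-exo-trig mode, C4 attacking the C3=O carbon with the oxygen left outside the ring, through a chair-like array in which C4a and C8a are the flat corners. C3 is controlled by C2: ring B sits equatorial and the samarium-bound aldehyde oxygen is expected to take the equatorial site trans to it, the usual outcome in which the new oxygen ends anti to the substituent on the neighbouring carbon. C4 is controlled by the metal: both oxygens stay on one samarium, so O4 forms cis to O3 and ring D trans to it; this centre is erased in step 13, so only the C2-to-C3 relay has to be selective. The step needs ring closure to outrun simple reduction, intermolecular coupling and reductive loss of the aryloxy group next to the aldehyde; the six-membered tether, high dilution, the absence of HMPA and proton donors, and the low temperature are meant to secure this. C2 keeps its configuration only if 15 is made and used cold, which is why it is not stored.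

Step 12
Reactants: 16 3,4-cis-diol
Product: 17 (2R,3R,4R)-7-(benzyloxy)-2-[4-(benzyloxy)phenyl]-3-[(di-tert-butylsilyl)oxy]-4-{(2R,3R)-3,5,7-tris(benzyloxy)-2-[4-(benzyloxy)phenyl]chroman-8-yl}chroman-4-ol
Conditions: t-Bu2SiHCl, imidazole, DMAP (cat.), DMF, 0 °C → rt
Reagents that add atoms: di-tert-butylchlorosilane, CC(C)(C)[SiH](Cl)C(C)(C)C
Why: Silylation of the secondary alcohol; the tertiary diarylcarbinol is too hindered to react and the Si–H bond is inert to imidazole.

Step 13
Reactants: 17 O3 hydridosilyl ether
Product: 19 (2R,3S,4S)-7-(benzyloxy)-2-[4-(benzyloxy)phenyl]-4-{(2R,3R)-3,5,7-tris(benzyloxy)-2-[4-(benzyloxy)phenyl]chroman-8-yl}chroman-3-ol, via silyl trifluoroacetate 18 (not isolated)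
Conditions: TFA (5 equiv), CH2Cl2, −40 → 0 °C; then HF·pyridine, THF, 0 °C → rt
Reagents that add atoms: none
Why: Proposed new method: TFA ionises the tertiary C4 carbinol to a diarylmethyl cation stabilised by the ortho and para oxygens of rings A and D; allylic strain against ring D pushes the C3 silyloxy group pseudo-axial, and the only hydride in the flask, the Si–H on O3, can reach C4 solely on the face of O3 through a five-membered O–Si–H···C array, so H4 arrives cis to O3 and ring D ends trans to it (4S); trifluoroacetate captures the silicon (18) and HF·pyridine removes it. The closest known reaction types are the silicon-tethered intramolecular ionic hydrogenation of benzylic cations by a hydridosilyl ether of a neighbouring hydroxyl and the intramolecular hydrosilylation of α-hydroxy ketones; an untethered hydride would be expected to enter anti to O3 and give the C4 epimer.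

Step 14
Reactants: 19 hexa-O-benzyl dimer with free 3-OH
Product: 20 (2R,3S,4S)-2-(4-hydroxyphenyl)-4-[(2R,3R)-3,5,7-trihydroxy-2-(4-hydroxyphenyl)chroman-8-yl]chromane-3,7-diol
Conditions: H2 (1 atm), Pd(OH)2/C, THF/MeOH, rt
Reagents that add atoms: none
Why: Hydrogenolysis of the six benzyl ethers, the usual last step for benzylated flavan-3-ol oligomers; no stereocentre is involved.

## Compound list

1 | (−)-epiafzelechin, (2R,3R)-2-(4-hydroxyphenyl)chromane-3,5,7-triol | Oc1ccc([C@H]2Oc3cc(O)cc(O)c3C[C@H]2O)cc1 | starting material
2 | (2R,3R)-5,7-bis(benzyloxy)-2-[4-(benzyloxy)phenyl]chroman-3-ol | c9ccccc9COc1ccc([C@H]2Oc3cc(OCc9ccccc9)cc(OCc9ccccc9)c3C[C@H]2O)cc1 | intermediate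
3 | (2R,3R)-3,5,7-tris(benzyloxy)-2-[4-(benzyloxy)phenyl]chromane | c9ccccc9COc1ccc([C@H]2Oc3cc(OCc9ccccc9)cc(OCc9ccccc9)c3C[C@H]2OCc9ccccc9)cc1 | intermediate
4 | (2R,3R)-3,5,7-tris(benzyloxy)-2-[4-(benzyloxy)phenyl]-8-bromochromane | c9ccccc9COc1ccc([C@H]2Oc3c(Br)c(OCc9ccccc9)cc(OCc9ccccc9)c3C[C@H]2OCc9ccccc9)cc1 | intermediate
5 | (S)-4-hydroxymandelic acid | O=C(O)[C@@H](O)c1ccc(O)cc1 | starting material
6 | benzyl (S)-2-[4-(benzyloxy)phenyl]-2-hydroxyacetate | O=C(OCc9ccccc9)[C@@H](O)c1ccc(OCc9ccccc9)cc1 | intermediate
7 | 4-(benzyloxy)-2-hydroxybenzaldehyde | O=Cc1ccc(OCc9ccccc9)cc1O | starting material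
8 | benzyl (R)-2-[5-(benzyloxy)-2-formylphenoxy]-2-[4-(benzyloxy)phenyl]acetate | O=C(OCc9ccccc9)[C@H](Oc1cc(OCc9ccccc9)ccc1C=O)c1ccc(OCc9ccccc9)cc1 | intermediate
9 | (R)-2-[5-(benzyloxy)-2-(hydroxymethyl)phenoxy]-2-[4-(benzyloxy)phenyl]ethan-1-ol | OC[C@H](Oc1cc(OCc9ccccc9)ccc1CO)c1ccc(OCc9ccccc9)cc1 | intermediate
10 | 4-(benzyloxy)-2-{(R)-1-[4-(benzyloxy)phenyl]-2-hydroxyethoxy}benzaldehyde | OC[C@H](Oc1cc(OCc9ccccc9)ccc1C=O)c1ccc(OCc9ccccc9)cc1 | intermediate
11 | 4-(benzyloxy)-2-{(R)-1-[4-(benzyloxy)phenyl]-2-[(tert-butyldimethylsilyl)oxy]ethoxy}benzaldehyde | CC(C)(C)[Si](C)(C)OC[C@H](Oc1cc(OCc9ccccc9)ccc1C=O)c1ccc(OCc9ccccc9)cc1 | intermediate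
12 | [(2R,3R)-3,5,7-tris(benzyloxy)-2-[4-(benzyloxy)phenyl]chroman-8-yl]lithium | [Li]c1c(OCc9ccccc9)cc(OCc9ccccc9)c2c1O[C@H](c1ccc(OCc9ccccc9)cc1)[C@H](OCc9ccccc9)C2 | intermediate (not isolated)
13 | silyl-protected carbinol, {4-(benzyloxy)-2-[(R)-1-[4-(benzyloxy)phenyl]-2-[(tert-butyldimethylsilyl)oxy]ethoxy]phenyl}[(2R,3R)-3,5,7-tris(benzyloxy)-2-[4-(benzyloxy)phenyl]chroman-8-yl]methanol, both carbinol epimers | CC(C)(C)[Si](C)(C)OC[C@H](Oc1cc(OCc9ccccc9)ccc1C(O)c1c(OCc9ccccc9)cc(OCc9ccccc9)c2c1O[C@H](c1ccc(OCc9ccccc9)cc1)[C@H](OCc9ccccc9)C2)c1ccc(OCc9ccccc9)cc1 | intermediate (not isolated)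
14 | (R)-2-[5-(benzyloxy)-2-{hydroxy[(2R,3R)-3,5,7-tris(benzyloxy)-2-[4-(benzyloxy)phenyl]chroman-8-yl]methyl}phenoxy]-2-[4-(benzyloxy)phenyl]ethan-1-ol, both carbinol epimers | OC[C@H](Oc1cc(OCc9ccccc9)ccc1C(O)c1c(OCc9ccccc9)cc(OCc9ccccc9)c2c1O[C@H](c1ccc(OCc9ccccc9)cc1)[C@H](OCc9ccccc9)C2)c1ccc(OCc9ccccc9)cc1 | intermediate
15 | (R)-2-[5-(benzyloxy)-2-{(2R,3R)-3,5,7-tris(benzyloxy)-2-[4-(benzyloxy)phenyl]chromane-8-carbonyl}phenoxy]-2-[4-(benzyloxy)phenyl]acetaldehyde | O=C[C@H](Oc1cc(OCc9ccccc9)ccc1C(=O)c1c(OCc9ccccc9)cc(OCc9ccccc9)c2c1O[C@H](c1ccc(OCc9ccccc9)cc1)[C@H](OCc9ccccc9)C2)c1ccc(OCc9ccccc9)cc1 | intermediate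
16 | (2R,3R,4R)-7-(benzyloxy)-2-[4-(benzyloxy)phenyl]-4-{(2R,3R)-3,5,7-tris(benzyloxy)-2-[4-(benzyloxy)phenyl]chroman-8-yl}chromane-3,4-diol | c9ccccc9COc1ccc([C@H]2Oc3cc(OCc9ccccc9)ccc3[C@@](O)(c3c(OCc9ccccc9)cc(OCc9ccccc9)c4c3O[C@H](c3ccc(OCc9ccccc9)cc3)[C@H](OCc9ccccc9)C4)[C@@H]2O)cc1 | intermediate
17 | (2R,3R,4R)-7-(benzyloxy)-2-[4-(benzyloxy)phenyl]-3-[(di-tert-butylsilyl)oxy]-4-{(2R,3R)-3,5,7-tris(benzyloxy)-2-[4-(benzyloxy)phenyl]chroman-8-yl}chroman-4-ol | c9ccccc9COc1ccc([C@H]2Oc3cc(OCc9ccccc9)ccc3[C@@](O)(c3c(OCc9ccccc9)cc(OCc9ccccc9)c4c3O[C@H](c3ccc(OCc9ccccc9)cc3)[C@H](OCc9ccccc9)C4)[C@@H]2O[SiH](C(C)(C)C)C(C)(C)C)cc1 | intermediate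
18 | O3-[di-tert-butyl(trifluoroacetoxy)silyl] ether of 19, (2R,3S,4S) | c9ccccc9COc1ccc([C@H]2Oc3cc(OCc9ccccc9)ccc3[C@@H](c3c(OCc9ccccc9)cc(OCc9ccccc9)c4c3O[C@H](c3ccc(OCc9ccccc9)cc3)[C@H](OCc9ccccc9)C4)[C@@H]2O[Si](OC(=O)C(F)(F)F)(C(C)(C)C)C(C)(C)C)cc1 | intermediate (not isolated)
19 | (2R,3S,4S)-7-(benzyloxy)-2-[4-(benzyloxy)phenyl]-4-{(2R,3R)-3,5,7-tris(benzyloxy)-2-[4-(benzyloxy)phenyl]chroman-8-yl}chroman-3-ol | c9ccccc9COc1ccc([C@H]2Oc3cc(OCc9ccccc9)ccc3[C@@H](c3c(OCc9ccccc9)cc(OCc9ccccc9)c4c3O[C@H](c3ccc(OCc9ccccc9)cc3)[C@H](OCc9ccccc9)C4)[C@@H]2O)cc1 | intermediate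
20 | (2R,3S,4S)-2-(4-hydroxyphenyl)-4-[(2R,3R)-3,5,7-trihydroxy-2-(4-hydroxyphenyl)chroman-8-yl]chromane-3,7-diol | Oc1ccc([C@H]2Oc3cc(O)ccc3[C@@H](c3c(O)cc(O)c4c3O[C@H](c3ccc(O)cc3)[C@H](O)C4)[C@@H]2O)cc1 | target

Total step count: 14. Longest linear sequence: 11 steps (5 to 20, steps 4–14); the lower unit enters at step 9 after three steps of its own.

## Least certain steps

**Step 13 (Proposed new method).** Hydride transfer through the five-membered O–Si–H···C4 array may be slower than the alternatives open to the C4 cation. These are a 1,2-hydride shift from C3 (rearrangement to the 3-ketone), opening of ring C at O1–C2, and hydride transfer between two molecules, which would deliver hydrogen anti to O3 and give the C4 epimer. The fallback uses known reactions, sets out from 16 and comes back at 19. 1,1'-Thiocarbonyldiimidazole with DMAP in toluene at 60 °C should convert the cis-diol into the cyclic 3,4-thionocarbonate F1. Corey–Winter olefination of F1 with 1,3-dimethyl-2-phenyl-1,3,2-diazaphospholidine in THF at 40 °C removes both oxygens and gives the 4-aryl-2H-chromene F2. Hydroboration of F2 with BH3·THF at 0 °C, then NaOH/H2O2, places boron on C3 and hydrogen on C4 on the same face, anti to ring B, and so gives 19. This path is one step longer and discards the C3 centre made in step 11, but it resets C3 and C4 together from C2, so it also absorbs poor selectivity at C3 in step 11. F2 should be kept below 40 °C, because 2H-chromenes can open and reclose thermally and so lose the C2 configuration.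

**Step 11 (key step).** The electron may go to the aldehyde and not to the hindered, twisted, electron-rich diaryl ketone. The aldehyde ketyl can then expel the ring A aryloxide from C2 or be reduced without coupling. Facial selectivity at C3 may also be poor. The fallback sets out from 9 and comes back at 17; it moves the reductive coupling to a simpler pair of aldehydes and brings ring D in afterwards. Dess–Martin oxidation of both alcohols of 9 gives dialdehyde F3. SmI2 at −78 °C couples its aryl aldehyde, which is reduced readily, with the neighbouring aldehyde to the 2,3-trans-3,4-cis flavan-3,4-diol F4. MnO2 oxidises only the benzylic 4-hydroxyl to the 3-hydroxyflavan-4-one F5, and t-Bu2SiHCl/imidazole gives silyl ether F6. Aryllithium 12, made from 4 as in step 9, adds to the C4 ketone anti to the C3 substituent and gives 17. The ketone–aldehyde coupling is given up in this case, but C3–C4 is still formed reductively and the rest of the route is unchanged.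

**Step 10.** C2 may epimerise through the enol of the α-aryloxy-α-aryl aldehyde during the double oxidation, concentration or any contact with silica. The fallback sets out from 14 and comes back at 15 and separates the two oxidations. MnO2 oxidises only the doubly benzylic carbinol and gives keto alcohol F7, which is stable and can be purified and stored. The primary alcohol of F7 is then oxidised with catalytic TEMPO and PhI(OAc)2 in CH2Cl2, and the solution of 15 is passed directly into step 11.

**Step 5.** Configuration may be partly lost, either by ionisation of the p-alkoxybenzylic oxyphosphonium or by enolisation of 8 before it is reduced. The fallback sets out from 6 and 7 and comes back at 8; it makes the C2–O1 bond by asymmetric catalysis instead of stereospecific substitution. Dess–Martin oxidation of 6 gives keto ester F8. Its tosylhydrazone and base give diazo ester F9. A catalytic enantioselective O–H insertion of F9 into phenol 7 (Rh2(O2CCPh3)4 with a chiral spiro phosphoric acid, antipode chosen for the R product) then gives 8.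

**Step 14.** Hydrogenolysis may also open the benzylic C2–O1 bonds, or stall before all six ethers are gone, and the free polyphenol oxidises in air. The fallback sets out from 19 and comes back at 20 without a new compound: BCl3 with pentamethylbenzene as cation scavenger in CH2Cl2 at −78 °C cleaves the benzyl ethers by a Lewis acid pathway.

## Further compounds

F1 | step 13 | cyclic 3,4-thionocarbonate of 16 | c9ccccc9COc1ccc([C@H]2Oc3cc(OCc9ccccc9)ccc3[C@@](OC5=S)(c3c(OCc9ccccc9)cc(OCc9ccccc9)c4c3O[C@H](c3ccc(OCc9ccccc9)cc3)[C@H](OCc9ccccc9)C4)[C@@H]2O5)cc1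
F2 | step 13 | (S)-7-(benzyloxy)-2-[4-(benzyloxy)phenyl]-4-{(2R,3R)-3,5,7-tris(benzyloxy)-2-[4-(benzyloxy)phenyl]chroman-8-yl}-2H-chromene | c9ccccc9COc1ccc([C@H]2Oc3cc(OCc9ccccc9)ccc3C(c3c(OCc9ccccc9)cc(OCc9ccccc9)c4c3O[C@H](c3ccc(OCc9ccccc9)cc3)[C@H](OCc9ccccc9)C4)=C2)cc1
F3 | step 11 | 4-(benzyloxy)-2-{(R)-1-[4-(benzyloxy)phenyl]-2-oxoethoxy}benzaldehyde | O=C[C@H](Oc1cc(OCc9ccccc9)ccc1C=O)c1ccc(OCc9ccccc9)cc1
F4 | step 11 | (2R,3S,4S)-7-(benzyloxy)-2-[4-(benzyloxy)phenyl]chromane-3,4-diol | c9ccccc9COc1ccc([C@H]2Oc3cc(OCc9ccccc9)ccc3[C@H](O)[C@@H]2O)cc1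
F5 | step 11 | (2R,3R)-7-(benzyloxy)-2-[4-(benzyloxy)phenyl]-3-hydroxychroman-4-one | c9ccccc9COc1ccc([C@H]2Oc3cc(OCc9ccccc9)ccc3C(=O)[C@@H]2O)cc1
F6 | step 11 | (2R,3R)-7-(benzyloxy)-2-[4-(benzyloxy)phenyl]-3-[(di-tert-butylsilyl)oxy]chroman-4-one | c9ccccc9COc1ccc([C@H]2Oc3cc(OCc9ccccc9)ccc3C(=O)[C@@H]2O[SiH](C(C)(C)C)C(C)(C)C)cc1
F7 | step 10 | {4-(benzyloxy)-2-[(R)-1-[4-(benzyloxy)phenyl]-2-hydroxyethoxy]phenyl}[(2R,3R)-3,5,7-tris(benzyloxy)-2-[4-(benzyloxy)phenyl]chroman-8-yl]methanone | OC[C@H](Oc1cc(OCc9ccccc9)ccc1C(=O)c1c(OCc9ccccc9)cc(OCc9ccccc9)c2c1O[C@H](c1ccc(OCc9ccccc9)cc1)[C@H](OCc9ccccc9)C2)c1ccc(OCc9ccccc9)cc1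
F8 | step 5 | benzyl 2-[4-(benzyloxy)phenyl]-2-oxoacetate | O=C(OCc9ccccc9)C(=O)c1ccc(OCc9ccccc9)cc1
F9 | step 5 | benzyl 2-diazo-2-[4-(benzyloxy)phenyl]acetate | O=C(OCc9ccccc9)C(=[N+]=[N-])c1ccc(OCc9ccccc9)cc1
F0 | step 14 | none | none
A1 | alternative 1 | hexa-O-benzyl derivative of 20 with benzylated upper 3-OH and free lower 3-OH | c9ccccc9COc1ccc([C@H]2Oc3cc(OCc9ccccc9)ccc3[C@@H](c3c(OCc9ccccc9)cc(OCc9ccccc9)c4c3O[C@H](c3ccc(OCc9ccccc9)cc3)[C@H](O)C4)[C@@H]2OCc9ccccc9)cc1
A2 | alternative 1 | epoxy ether: upper unit bonded at C4 to a 2,4-bis(benzyloxy)-6-{[4-(benzyloxy)phenyl](oxiran-2-yl)methoxy}phenyl ring | c9ccccc9COc1ccc([C@H]2Oc3cc(OCc9ccccc9)ccc3[C@@H](c3c(OCc9ccccc9)cc(OCc9ccccc9)cc3O[C@H](c3ccc(OCc9ccccc9)cc3)[C@H]4CO4)[C@@H]2OCc9ccccc9)cc1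
A3 | alternative 2 | hexa-O-benzyl 3-deoxy-3-(pinacolboryl) analogue of 20 | c9ccccc9COc1ccc([C@H]2Oc3cc(OCc9ccccc9)ccc3[C@@H](c3c(OCc9ccccc9)cc(OCc9ccccc9)c4c3O[C@H](c3ccc(OCc9ccccc9)cc3)[C@H](OCc9ccccc9)C4)[C@@H]2B5OC(C)(C)C(C)(C)O5)cc1
A4 | alternative 2 | [(2R,3R)-3,5,7-tris(benzyloxy)-2-[4-(benzyloxy)phenyl]chroman-8-yl]magnesium bromide | Br[Mg]c1c(OCc9ccccc9)cc(OCc9ccccc9)c2c1O[C@H](c1ccc(OCc9ccccc9)cc1)[C@H](OCc9ccccc9)C2
A5 | alternative 2 | 4-(benzyloxy)-2-[(tert-butoxycarbonyl)oxy]benzaldehyde | O=Cc1ccc(OCc9ccccc9)cc1OC(=O)OC(C)(C)C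
A6 | alternative 2 | o-quinone methide, 3-(benzyloxy)-6-{[(2R,3R)-3,5,7-tris(benzyloxy)-2-[4-(benzyloxy)phenyl]chroman-8-yl]methylidene}cyclohexa-2,4-dien-1-one | O=C1C=C(OCc9ccccc9)C=CC1=Cc1c(OCc9ccccc9)cc(OCc9ccccc9)c2c1O[C@H](c1ccc(OCc9ccccc9)cc1)[C@H](OCc9ccccc9)C2
A7 | alternative 2 | (E)-2-[4-(benzyloxy)styryl]-4,4,5,5-tetramethyl-1,3,2-dioxaborolane | CC1(C)OB(/C=C/c2ccc(OCc9ccccc9)cc2)OC1(C)C
A8 | alternative 3 | hepta-O-benzyl derivative of 20 | c9ccccc9COc1ccc([C@H]2Oc3cc(OCc9ccccc9)ccc3[C@@H](c3c(OCc9ccccc9)cc(OCc9ccccc9)c4c3O[C@H](c3ccc(OCc9ccccc9)cc3)[C@H](OCc9ccccc9)C4)[C@@H]2OCc9ccccc9)cc1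
A9 | alternative 3 | open-chain bromo alcohol, 2-(benzyloxy)-3-[4-(benzyloxy)-2-bromophenyl]-1-[4-(benzyloxy)phenyl]-3-[(2R,3R)-3,5,7-tris(benzyloxy)-2-[4-(benzyloxy)phenyl]chroman-8-yl]propan-1-ol with the configuration of 20 at all three chain carbons | c9ccccc9COc1ccc([C@@H](O)[C@@H](OCc9ccccc9)[C@H](c3c(OCc9ccccc9)cc(OCc9ccccc9)c4c3O[C@H](c3ccc(OCc9ccccc9)cc3)[C@H](OCc9ccccc9)C4)c3ccc(OCc9ccccc9)cc3Br)cc1
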